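**Retrosynthetic overview**
- Numbering: cyclopenta[c]pyran (C1, O2, C3, C4, C4a, C5, C6, C7, C7a); ring A is the pyran, ring B the five-membered carbocycle. The plan rests on C6 and C7 of ring B being a hidden α-ketol: with oxygen in place of the C6 alkylidene, C6(=O)–C7(OH)(CH3) is what an acyl anion at C6 gives on adding to a methyl ketone at C7.
- The Z enone C6=CH–C(=O) is traced back to a C6 propargylic alcohol (Meyer–Schuster rearrangement), made by adding the acetylide of (S)-3-methylnon-1-yne to the C6 ketone of the C7-O-silylated ketol.
- Key disconnection C6–C7: a chiral triazolium carbene benzoin cyclisation of a pyran-4-ylidene keto-aldehyde closes ring B and sets C7.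
- The keto-aldehyde comes from a 3-acetyl-4-methoxypyrylium salt and the sodium enolate of methyl formylacetate; the 3-acetyl-4-pyranone (ring A) comes from acetylketene and an enaminone.
- The side-chain alkyne comes from an octanoyl oxazolidinone by auxiliary-controlled methylation, reduction, oxidation and one-carbon alkyne homologation. Ring order: A, then B.

Key step: step 5

Remark: the sense of induction of the aminoindanol triazolium catalyst on this substrate is assumed from a hydrogen-bonded transition-state model; should the (5aS,10bR) salt give the (7R) ketol, its (5aR,10bS) enantiomer is used under otherwise identical conditions.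

**Step 1**
Reactants: 1 2,2,6-trimethyl-4H-1,3-dioxin-4-one; 2 (E)-4-(dimethylamino)but-3-en-2-one
Product: 3 3-acetyl-6-methyl-4H-pyran-4-one
Conditions: xylene, 135 °C, slow addition of 1 to 2 (1.5 equiv), acetone distilled off
Reagents that add atoms: none
Why: thermal retro-[4+2] of the dioxinone releases acetylketene, which C-acylates the nucleophilic α-carbon of the tertiary enaminone, and the enol oxygen of the new acetoacetyl unit then closes onto the aminomethylene carbon with loss of dimethylamine (acylketene–enaminone annulation to a 4-pyranone).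

**Step 2**
Reactants: 3 3-acetyl-6-methyl-4H-pyran-4-one
Product: 4 3-acetyl-4-methoxy-6-methylpyrylium trifluoromethanesulfonate
Conditions: MeOTf (1.1 equiv), CH2Cl2, 0 °C → rt; precipitated with dry Et2O under argon
Reagents that add atoms: methyl trifluoromethanesulfonate, COS(=O)(=O)C(F)(F)F
Why: O-methylation of a 4-pyranone at its vinylogous-ester carbonyl oxygen, the most nucleophilic site, gives the aromatic 4-methoxypyrylium salt.

**Step 3**
Reactants: 5 methyl acetate; 6 methyl formate
Product: 7 sodium (E)-3-methoxy-3-oxoprop-1-en-1-olate (sodium enolate of methyl 3-oxopropanoate)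
Conditions: NaH, cat. MeOH, THF, 0 °C → rt; salt filtered, washed with Et2O, dried
Reagents that add atoms: sodium hydride, [Na+].[H-]
Why: crossed Claisen condensation in which the enolate of methyl acetate is formylated by the non-enolisable methyl formate, the product leaving the equilibrium as its insoluble sodium enolate.

**Step 4**
Reactants: 4 3-acetyl-4-methoxy-6-methylpyrylium trifluoromethanesulfonate; 7 sodium (E)-3-methoxy-3-oxoprop-1-en-1-olate
Product: 8 methyl (2E)-2-(3-acetyl-6-methyl-4H-pyran-4-ylidene)-3-oxopropanoate
Conditions: 7 (1.3 equiv), MeCN, −30 °C → rt, then 50 °C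
Reagents that add atoms: none
Why: addition–elimination condensation of a 4-alkoxypyrylium salt with an active-methylene carbanion, in which the central carbon of the enolate adds at C4 and methanol is lost irreversibly to the push-pull ylidene, whereas adducts of so stabilised a carbanion at C2 or C6 can revert on warming.

**Step 5**
Reactants: 8 methyl (2E)-2-(3-acetyl-6-methyl-4H-pyran-4-ylidene)-3-oxopropanoate
Product: 9 methyl (7S)-7-hydroxy-3,7-dimethyl-6-oxo-6,7-dihydrocyclopenta[c]pyran-5-carboxylate
Conditions: (5aS,10bR)-2-(pentafluorophenyl)-5a,10b-dihydro-4H,6H-indeno[2,1-b][1,2,4]triazolo[4,3-d][1,4]oxazin-2-ium tetrafluoroborate (15 mol%), Et3N (15 mol%), 4 Å MS, toluene, rt → 40 °C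
Reagents that add atoms: none
Why: Proposed new method: the triazolylidene released by Et3N adds to the formyl carbon of 8, proton transfer gives the hydroxy-enamine (acyl-anion equivalent) centred on C6, this carbon attacks the acetyl carbonyl carbon (C7), and collapse of the adduct returns the carbene and leaves the C6 ketone of 9. The closest known reaction type is the chiral-triazolium-catalysed intramolecular crossed aldehyde–ketone benzoin cyclisation of aryl and alkyl keto-aldehydes to five- and six-membered tertiary α-ketols; new here is the donor, a push-pull (doubly vinylogous formate) aldehyde, which should still accept the carbene because the geminal ester shares the donation of the ring oxygen, much as furfural and 4-methoxybenzaldehyde remain competent benzoin donors. Ring B closes in the 5-exo-trig mode onto the ketone carbonyl, the former exocyclic C4a=C5 bond becoming endocyclic. The C7 stereocentre is controlled by the catalyst: the fused indane of the aminoindanol backbone blocks one face of the hydroxy-enamine, and the O–H···O=C hydrogen bond to the acetyl oxygen fixes a compact bicyclic transition state that presents one enantioface of the ketone to C6. The step needs chemoselectivity for the crossed mode, and the substrate secures it: only the formyl group can become the acyl anion, only the acetyl carbonyl is within reach, and the homoenolate channel of enals is closed because its β-carbon is the fully substituted ring carbon C4a. Easy rotation about the polarised exocyclic double bond lets both geometric isomers of 8 reach the reactive conformer, conjugation of the new C6 ketone with O2 through C5=C4a and C4=C3 pulls the equilibrium to 9, and the weak base with the weakly basic N-C6F5 carbene keeps aldol closure of the acetyl methyl onto the formyl group slow.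

**Step 6**
Reactants: 9 methyl (7S)-7-hydroxy-3,7-dimethyl-6-oxo-6,7-dihydrocyclopenta[c]pyran-5-carboxylate
Product: 10 methyl (7S)-3,7-dimethyl-6-oxo-7-[(triethylsilyl)oxy]-6,7-dihydrocyclopenta[c]pyran-5-carboxylate
Conditions: TESOTf, 2,6-lutidine, CH2Cl2, −78 → 0 °C
Reagents that add atoms: triethylsilyl trifluoromethanesulfonate, CC[Si](CC)(CC)OS(=O)(=O)C(F)(F)F
Why: silyl triflate silylation of a hindered tertiary alcohol, which masks the C7 hydroxyl that would otherwise consume acetylide in step 12 and add to the gold-activated alkyne in step 13 (cyclisation of alkyne-1,2-diols).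

**Step 7**
Reactants: 11 (S)-4-benzyloxazolidin-2-one; 12 octanoyl chloride
Product: 13 (S)-4-benzyl-3-octanoyloxazolidin-2-one
Conditions: Et3N, DMAP (cat.), CH2Cl2, 0 °C → rt
Reagents that add atoms: none
Why: DMAP-catalysed N-acylation of the oxazolidinone by the acid chloride.

**Step 8**
Reactants: 13 (S)-4-benzyl-3-octanoyloxazolidin-2-one
Product: 15 (S)-4-benzyl-3-[(S)-2-methyloctanoyl]oxazolidin-2-one, via sodium Z-enolate 14 (not isolated)
Conditions: NaHMDS, THF, −78 °C; MeI, −78 → −40 °C
Reagents that add atoms: iodomethane, IC
Why: auxiliary-controlled enolate alkylation, in which the chelated Z-enolate is methylated on the face away from the benzyl group and so sets the (S) centre of the side chain.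

**Step 9**
Reactants: 15 (S)-4-benzyl-3-[(S)-2-methyloctanoyl]oxazolidin-2-one
Product: 16 (S)-2-methyloctan-1-ol
Conditions: LiBH4, MeOH (1 equiv), Et2O, 0 °C; auxiliary 11 recovered
Reagents that add atoms: none
Why: borohydride reduction of the N-acyl oxazolidinone at the exocyclic carbonyl releases the primary alcohol without touching the α-stereocentre.

**Step 10**
Reactants: 16 (S)-2-methyloctan-1-ol
Product: 17 (S)-2-methyloctanal
Conditions: Dess–Martin periodinane, NaHCO3, CH2Cl2, 0 °C → rt; used at once
Reagents that add atoms: none
Why: oxidation of a primary alcohol by a pentavalent iodine reagent under buffered, non-basic conditions that should not epimerise the α-branched aldehyde.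

**Step 11**
Reactants: 17 (S)-2-methyloctanal
Product: 18 (S)-3-methylnon-1-yne
Conditions: dimethyl (1-diazo-2-oxopropyl)phosphonate, K2CO3, MeOH, 0 °C → rt
Reagents that add atoms: dimethyl (1-diazo-2-oxopropyl)phosphonate, COP(=O)(OC)C(=[N+]=[N-])C(C)=O
Why: Seyferth–Gilbert homologation in the Ohira–Bestmann variant, in which the diazomethylphosphonate anion formed by methanolysis adds to the aldehyde and the alkylidene carbene left after loss of phosphate and N2 rearranges by 1,2-hydride shift to the terminal alkyne under conditions mild enough to keep the α-centre.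

**Step 12**
Reactants: 18 (S)-3-methylnon-1-yne; 10 methyl (7S)-3,7-dimethyl-6-oxo-7-[(triethylsilyl)oxy]-6,7-dihydrocyclopenta[c]pyran-5-carboxylate
Product: 20 methyl (7S)-6-hydroxy-3,7-dimethyl-6-[(3S)-3-methylnon-1-yn-1-yl]-7-[(triethylsilyl)oxy]-6,7-dihydrocyclopenta[c]pyran-5-carboxylate (mixture of C6 epimers), via lithium (S)-3-methylnon-1-yn-1-ide 19 (not isolated)
Conditions: 18 (1.5 equiv), n-BuLi, THF, −78 °C; anhydrous CeCl3, −78 °C; then 10, −78 °C; sat. aq. NH4Cl at −78 °C
Reagents that add atoms: none
Why: 1,2-addition of a lithium acetylide promoted by CeCl3 to a hindered, non-enolisable vinylogous-ester ketone, the oxophilic and weakly basic cerium-modified reagent favouring the C6 carbonyl over conjugate addition at C1 and over the ester; the configuration of the new C6 carbinol is of no consequence because C6 becomes trigonal in step 13.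

**Step 13**
Reactants: 20 methyl (7S)-6-hydroxy-3,7-dimethyl-6-[(3S)-3-methylnon-1-yn-1-yl]-7-[(triethylsilyl)oxy]-6,7-dihydrocyclopenta[c]pyran-5-carboxylate
Product: 21 methyl (6Z,7R)-3,7-dimethyl-6-[(3S)-3-methyl-2-oxononylidene]-7-[(triethylsilyl)oxy]-6,7-dihydrocyclopenta[c]pyran-5-carboxylate
Conditions: Ph3PAuNTf2 (5 mol%), MeOH (1 equiv), toluene, rt
Reagents that add atoms: none
Why: Meyer–Schuster rearrangement catalysed by monovalent gold (formal 1,3-shift of the tertiary propargylic hydroxyl to the alkyne terminus, then tautomerisation of the allenol), with no Rupe pathway because C5 and C7 carry no hydrogen; the Z geometry is expected as the thermodynamic one, since the E isomer would press the acyl group against the in-plane C5 ester.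

**Step 14**
Reactants: 21 methyl (6Z,7R)-3,7-dimethyl-6-[(3S)-3-methyl-2-oxononylidene]-7-[(triethylsilyl)oxy]-6,7-dihydrocyclopenta[c]pyran-5-carboxylate
Product: 22 methyl (6Z,7R)-7-hydroxy-3,7-dimethyl-6-[(3S)-3-methyl-2-oxononylidene]-6,7-dihydrocyclopenta[c]pyran-5-carboxylate (target, CNP0253314.1)
Conditions: HF·pyridine, pyridine, THF, 0 °C → rt
Reagents that add atoms: none
Why: fluoride cleavage of the tertiary triethylsilyl ether under buffered, non-basic conditions that should spare the epimerisable centre next to the ketone and the Z enone, whose geometry is then held by the O–H···O=C hydrogen bond.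

**Compound list**
1 | 2,2,6-trimethyl-4H-1,3-dioxin-4-one | CC1=CC(=O)OC(C)(C)O1 | starting material
2 | (E)-4-(dimethylamino)but-3-en-2-one | CN(C)/C=C/C(C)=O | starting material
3 | 3-acetyl-6-methyl-4H-pyran-4-one | CC(=O)C1=COC(C)=CC1=O | intermediate
4 | 3-acetyl-4-methoxy-6-methylpyrylium trifluoromethanesulfonate | COc1c(C(C)=O)c[o+]c(C)c1.[O-]S(=O)(=O)C(F)(F)F | intermediate
5 | methyl acetate | COC(C)=O | starting material
6 | methyl formate | COC=O | starting material
7 | sodium (E)-3-methoxy-3-oxoprop-1-en-1-olate | [Na+].[O-]/C=C/C(=O)OC | intermediate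
8 | methyl (2E)-2-(3-acetyl-6-methyl-4H-pyran-4-ylidene)-3-oxopropanoate | O=C/C(C(=O)OC)=C1/C=C(C)OC=C1C(C)=O | intermediate
9 | methyl (7S)-7-hydroxy-3,7-dimethyl-6-oxo-6,7-dihydrocyclopenta[c]pyran-5-carboxylate | O=C1C(C(=O)OC)=C2C=C(C)OC=C2[C@]1(C)O | intermediate
10 | methyl (7S)-3,7-dimethyl-6-oxo-7-[(triethylsilyl)oxy]-6,7-dihydrocyclopenta[c]pyran-5-carboxylate | O=C1C(C(=O)OC)=C2C=C(C)OC=C2[C@]1(C)O[Si](CC)(CC)CC | intermediate
11 | (S)-4-benzyloxazolidin-2-one | O=C1OC[C@H](Cc2ccccc2)N1 | starting material
12 | octanoyl chloride | CCCCCCCC(Cl)=O | starting material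
13 | (S)-4-benzyl-3-octanoyloxazolidin-2-one | CCCCCCCC(=O)N1[C@@H](Cc2ccccc2)COC1=O | intermediate
14 | sodium Z-enolate of 13 (not isolated) | [Na+].CCCCCC/C=C(\[O-])N1[C@@H](Cc2ccccc2)COC1=O | intermediate
15 | (S)-4-benzyl-3-[(S)-2-methyloctanoyl]oxazolidin-2-one | CCCCCC[C@H](C)C(=O)N1[C@@H](Cc2ccccc2)COC1=O | intermediate
16 | (S)-2-methyloctan-1-ol | CCCCCC[C@H](C)CO | intermediate
17 | (S)-2-methyloctanal | CCCCCC[C@H](C)C=O | intermediate
18 | (S)-3-methylnon-1-yne | CCCCCC[C@H](C)C#C | intermediate
19 | lithium (S)-3-methylnon-1-yn-1-ide (not isolated) | [Li+].CCCCCC[C@H](C)C#[C-] | intermediate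
20 | methyl (7S)-6-hydroxy-3,7-dimethyl-6-[(3S)-3-methylnon-1-yn-1-yl]-7-[(triethylsilyl)oxy]-6,7-dihydrocyclopenta[c]pyran-5-carboxylate (C6 epimers) | CCCCCC[C@H](C)C#CC1(O)C(C(=O)OC)=C2C=C(C)OC=C2[C@]1(C)O[Si](CC)(CC)CC | intermediate
21 | methyl (6Z,7R)-3,7-dimethyl-6-[(3S)-3-methyl-2-oxononylidene]-7-[(triethylsilyl)oxy]-6,7-dihydrocyclopenta[c]pyran-5-carboxylate | CCCCCC[C@H](C)C(=O)/C=C1/C(C(=O)OC)=C2C=C(C)OC=C2[C@]1(C)O[Si](CC)(CC)CC | intermediate
22 | methyl (6Z,7R)-7-hydroxy-3,7-dimethyl-6-[(3S)-3-methyl-2-oxononylidene]-6,7-dihydrocyclopenta[c]pyran-5-carboxylate | CCCCCC[C@H](C)C(=O)/C=C1/C(C(=O)OC)=C2C=C(C)OC=C2[C@]1(C)O | target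

**Step count**
Total: 14 steps. Longest linear sequence: 8 steps (steps 1, 2, 4, 5, 6, 12, 13, 14 from compound 1; the side-chain branch, steps 7 to 14 from compound 11, is equally long).

**Steps most likely to fail**

1. Step 5 (key step, proposed new method). The carbene may fail to engage the electron-rich, hindered formyl group; the base may instead start aldol closure of the acetyl methyl onto the formyl group; or the facial discrimination at the acetyl carbonyl may be poor. The fallback uses known chemistry, sets out from 8 and returns at 9, and forms the C6–C7 bond reductively instead of by umpolung. Keto-aldehyde 8 is cyclised by a pinacol coupling with samarium diiodide (SmI2, t-BuOH, THF, −78 °C) to the cis-diol methyl rac-(6R,7S)-6,7-dihydroxy-3,7-dimethyl-6,7-dihydrocyclopenta[c]pyran-5-carboxylate F1. The allylic secondary C6 hydroxyl is then oxidised selectively with MnO2 in CH2Cl2 to the racemic ketol methyl rac-7-hydroxy-3,7-dimethyl-6-oxo-6,7-dihydrocyclopenta[c]pyran-5-carboxylate F2. The enantiomers are separated by preparative HPLC on an amylose tris(3,5-dimethylphenylcarbamate) phase, the (7S) enantiomer being 9.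

2. Step 4. The enolate may add kinetically at the unsubstituted C2 of the pyrylium ring, which the 3-acetyl group activates, and the resulting 2H-pyran may ring-open before it can revert. The fallback sets out from 4 and returns at 8, and replaces the anionic nucleophile by a neutral enaminoester whose aldehyde carbon arrives as an iminium ion. Salt 4 is treated with methyl (E)-3-(dimethylamino)acrylate and 2,6-lutidine in MeCN. The enamine α-carbon adds at C4 (adducts at C2 are iminium ions that revert), and loss of methanol gives the vinylogous amidinium salt N-[2-(3-acetyl-6-methyl-4H-pyran-4-ylidene)-3-methoxy-3-oxopropylidene]-N-methylmethanaminium trifluoromethanesulfonate F3. Aqueous NaOAc hydrolyses it to 8.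

3. Step 13. The C6 carbinol may ionise to the cyclopenta[c]pyrylium cation, which methanol can capture at C1 or C3, or the rearrangement may give the wrong alkene geometry. The fallback sets out from 10 and 15 and returns at 21 (steps 9 to 13 are then not needed); it is an aldol addition and dehydration in place of alkynylation and rearrangement. Imide 15 is converted with Me(MeO)NH·HCl and AlMe3 into the amide (S)-N-methoxy-N,2-dimethyloctanamide F4, and MeMgBr then gives the methyl ketone (S)-3-methylnonan-2-one F5. Its kinetic lithium enolate (LDA, THF, −78 °C, methyl side) is added to ketone 10 in the presence of CeCl3 to give the aldol methyl (7S)-6-hydroxy-3,7-dimethyl-6-[(3S)-3-methyl-2-oxononyl]-7-[(triethylsilyl)oxy]-6,7-dihydrocyclopenta[c]pyran-5-carboxylate F6. Dehydration of the tertiary C6 alcohol with methyl N-(triethylammoniosulfonyl)carbamate (Burgess reagent) in toluene gives 21.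

**Further compounds**
F1 | step 5 | methyl rac-(6R,7S)-6,7-dihydroxy-3,7-dimethyl-6,7-dihydrocyclopenta[c]pyran-5-carboxylate (racemic cis-diol, one enantiomer drawn) | O[C@@H]1C(C(=O)OC)=C2C=C(C)OC=C2[C@]1(C)O
F2 | step 5 | methyl rac-7-hydroxy-3,7-dimethyl-6-oxo-6,7-dihydrocyclopenta[c]pyran-5-carboxylate | O=C1C(C(=O)OC)=C2C=C(C)OC=C2C1(C)O
F3 | step 4 | N-[2-(3-acetyl-6-methyl-4H-pyran-4-ylidene)-3-methoxy-3-oxopropylidene]-N-methylmethanaminium trifluoromethanesulfonate | C[N+](C)=C/C(C(=O)OC)=C1/C=C(C)OC=C1C(C)=O.[O-]S(=O)(=O)C(F)(F)F
F4 | step 13 | (S)-N-methoxy-N,2-dimethyloctanamide | CCCCCC[C@H](C)C(=O)N(C)OC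
F5 | step 13 | (S)-3-methylnonan-2-one | CCCCCC[C@H](C)C(C)=O
F6 | step 13 | methyl (7S)-6-hydroxy-3,7-dimethyl-6-[(3S)-3-methyl-2-oxononyl]-7-[(triethylsilyl)oxy]-6,7-dihydrocyclopenta[c]pyran-5-carboxylate | CCCCCC[C@H](C)C(=O)CC1(O)C(C(=O)OC)=C2C=C(C)OC=C2[C@]1(C)O[Si](CC)(CC)CC
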